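**Strategy.** Putraflavone is cut at O1''–C8a'' of pyranone ring C'' in the 8-aryl flavone unit. C8a'' sits between the biaryl carbon C8'' and the acyl-bearing C4a'', ortho to the C4'' ketone; a fluorine placed there is both an activated leaving group and a fixed marker for where the ring oxygen enters. In a single operation the enolate oxygen of a 1-(2-fluoroaryl)-3-(4-methoxyphenyl)propane-1,3-dione displaces fluoride and closes ring C'' next to the hindered biaryl bond, with no 6-aryl isomer possible. The precursor is a benzyl-protected fluorinated biaryl diketone carrying the future second flavone as a dioxolane-masked aldehyde; it is assembled from a symmetric dibromofluoroarene. Chalcone formation, oxidative cyclisation and hydrogenolysis then finish the target.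

Key step: step 9

Remarks on the chemistry (made before the steps):
- Locants with a double prime belong to the chromenone that carries the 4-methoxyphenyl group and the C8'' biaryl bond. Single primes belong to the linking hydroxyphenyl ring B. Unprimed locants belong to the 7-methoxychromenone.
- The two carbon substituents beside fluorine are brought in through bromine atoms set by electrophilic bromination, not by deprotonation beside fluorine. In a 3,5-bis(benzyloxy)fluorobenzene the carbon between the two oxygens and the benzylic C–H bonds would compete for an alkyllithium base.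
- The diketone is made from the aryl methyl ketone and 4-methoxybenzoyl chloride, which avoids an acid chloride stage in the presence of the acetal.
- Assumption: the aldehyde must stay masked as the dioxolane from step 5 to step 9, because a free formyl group would condense with the enolates of steps 8 and 9.
- The target has no stereocentre; the 3',8'' biaryl axis is left unspecified, as in the target structure.

**Route**

Step 1
Reactants: 1 5-fluororesorcinol
Product: 2 1,3-bis(benzyloxy)-5-fluorobenzene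
Conditions: BnBr (2.2 equiv), K2CO3, DMF, 60 °C
Reagents that add atoms: benzyl bromide, BrCc1ccccc1
Why: Williamson ether synthesis on two unhindered phenols; the aryl fluoride is inert to carbonate.

Step 2
Reactants: 2 1,3-bis(benzyloxy)-5-fluorobenzene
Product: 3 1,5-bis(benzyloxy)-2,4-dibromo-3-fluorobenzene
Conditions: NBS (2.05 equiv), MeCN, 0 °C to rt, dark
Reagents that add atoms: N-bromosuccinimide, O=C1CCC(=O)N1Br
Why: Electrophilic aromatic bromination; each of the two equivalent carbons beside fluorine is para to one benzyloxy group and ortho to the other, so both should react before the crowded carbon between the two oxygens, giving a symmetric dibromide.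

Step 3
Reactants: 3 1,5-bis(benzyloxy)-2,4-dibromo-3-fluorobenzene
Product: 5 1-[4,6-bis(benzyloxy)-3-bromo-2-fluorophenyl]ethan-1-one, via aryllithium 4 (not isolated)
Conditions: n-BuLi (1.0 equiv), THF, −78 °C, 15 min; then MeC(O)N(OMe)Me, −78 °C to 0 °C; aq. NH4Cl
Reagents that add atoms: N-methoxy-N-methylacetamide, CC(=O)N(C)OC
Why: Bromine–lithium exchange outruns deprotonation at −78 °C and the two bromines are equivalent, so one equivalent should give a single monolithio species (kept cold to prevent loss of LiF), which the Weinreb ketone synthesis converts to the methyl ketone without over-addition.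

Step 4
Reactants: 6 3-bromo-4-hydroxybenzaldehyde
Product: 7 4-(benzyloxy)-3-bromobenzaldehyde
Conditions: BnBr (1.1 equiv), K2CO3, DMF, rt
Reagents that add atoms: benzyl bromide, BrCc1ccccc1
Why: Williamson ether synthesis on an acidic para-formyl phenol.

Step 5
Reactants: 7 4-(benzyloxy)-3-bromobenzaldehyde
Product: 8 2-[4-(benzyloxy)-3-bromophenyl]-1,3-dioxolane
Conditions: ethylene glycol, TsOH·H2O (cat.), toluene, reflux, Dean–Stark
Reagents that add atoms: ethylene glycol, OCCO
Why: Acid-catalysed acetalisation driven by azeotropic removal of water; the dioxolane is stable to all basic steps up to step 9.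

Step 6
Reactants: 8 2-[4-(benzyloxy)-3-bromophenyl]-1,3-dioxolane
Product: 9 2-[2-(benzyloxy)-5-(1,3-dioxolan-2-yl)phenyl]-4,4,5,5-tetramethyl-1,3,2-dioxaborolane
Conditions: B2pin2, PdCl2(dppf) (3 mol%), KOAc, 1,4-dioxane, 90 °C
Reagents that add atoms: bis(pinacolato)diboron, CC1(C)OB(OC1(C)C)B1OC(C)(C)C(C)(C)O1
Why: Miyaura borylation of an aryl bromide; the weak acetate base limits homocoupling, and acetal and benzyl ether are inert.

Step 7
Reactants: 5 1-[4,6-bis(benzyloxy)-3-bromo-2-fluorophenyl]ethan-1-one; 9 2-[2-(benzyloxy)-5-(1,3-dioxolan-2-yl)phenyl]-4,4,5,5-tetramethyl-1,3,2-dioxaborolane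
Product: 10 1-{4,6-bis(benzyloxy)-3-[2-(benzyloxy)-5-(1,3-dioxolan-2-yl)phenyl]-2-fluorophenyl}ethan-1-one
Conditions: Pd(OAc)2 (5 mol%), SPhos (10 mol%), K3PO4, toluene/H2O (10:1), 90 °C
Reagents that add atoms: none
Why: Suzuki–Miyaura coupling with a dialkylbiarylphosphine ligand, the standard choice for tri-ortho-substituted biaryls from electron-rich bromides; zerovalent palladium inserts into C–Br and leaves the C–F bond alone.

Step 8
Reactants: 10 1-{4,6-bis(benzyloxy)-3-[2-(benzyloxy)-5-(1,3-dioxolan-2-yl)phenyl]-2-fluorophenyl}ethan-1-one; 11 4-methoxybenzoyl chloride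
Product: 13 1-{4,6-bis(benzyloxy)-3-[2-(benzyloxy)-5-(1,3-dioxolan-2-yl)phenyl]-2-fluorophenyl}-3-(4-methoxyphenyl)propane-1,3-dione, via lithium enolate 12 (not isolated)
Conditions: LiHMDS (2.2 equiv), THF, −78 °C; then 11 (1.0 equiv), −78 °C to 0 °C; aq. NH4Cl
Reagents that add atoms: none
Why: Claisen-type C-acylation of a methyl ketone lithium enolate by an aroyl chloride; the second equivalent of base deprotonates the diketone as it forms, which should prevent double acylation, and the cold, non-nucleophilic conditions leave the C–F bond intact.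

Step 9
Reactants: 13 1-{4,6-bis(benzyloxy)-3-[2-(benzyloxy)-5-(1,3-dioxolan-2-yl)phenyl]-2-fluorophenyl}-3-(4-methoxyphenyl)propane-1,3-dione
Product: 16 5,7-bis(benzyloxy)-8-[2-(benzyloxy)-5-(1,3-dioxolan-2-yl)phenyl]-2-(4-methoxyphenyl)-4H-chromen-4-one, via potassium enolate 14 (not isolated), via Meisenheimer adduct 15 (not isolated)
Conditions: K2CO3 (3 equiv), dry DMF, 90 °C, N2
Reagents that add atoms: none
Why: Carbonate converts the diketone into enolate 14, whose oxygen on the anisyl side adds to the fluorine-bearing C8a'' to give Meisenheimer adduct 15, with the charge carried through C4a'' onto the C4'' carbonyl oxygen, and loss of fluoride then restores the arene (intramolecular nucleophilic aromatic substitution by addition and elimination). The closest known reaction type is the carbonate-mediated cyclisation of 1-(2-fluorophenyl)-1,3-diketones to flavones. Ring C'' closes as a six-membered ring by attack on an sp2 carbon, formally 6-endo-trig across the C4a''–C8a'' bond that relays the charge. No stereocentre is created in 16, the sp3 C8a'' of 15 being transient and racemic. The step needs oxygen instead of carbon attack of the ambident enolate, which geometry secures because carbon attack would require a four-membered ring, and it needs a ring carbon that accepts the nucleophile, which the ortho C4'' carbonyl and the meta placement of the C5'' and C7'' benzyloxy groups provide. Regiochemistry cannot drift because O1'' can enter only where the single fluorine stood, so no 6-aryl flavone can form.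

Step 10
Reactants: 16 5,7-bis(benzyloxy)-8-[2-(benzyloxy)-5-(1,3-dioxolan-2-yl)phenyl]-2-(4-methoxyphenyl)-4H-chromen-4-one
Product: 17 4-(benzyloxy)-3-[5,7-bis(benzyloxy)-2-(4-methoxyphenyl)-4-oxo-4H-chromen-8-yl]benzaldehyde
Conditions: 2 M HCl, THF, rt
Reagents that add atoms: water, O
Why: Acid-catalysed acetal hydrolysis; the flavone and the benzyl ethers tolerate dilute acid at room temperature.

Step 11
Reactants: 18 2',6'-dihydroxy-4'-methoxyacetophenone
Product: 19 1-[2-(benzyloxy)-6-hydroxy-4-methoxyphenyl]ethan-1-one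
Conditions: BnBr (1.05 equiv), K2CO3, acetone, reflux
Reagents that add atoms: benzyl bromide, BrCc1ccccc1
Why: Williamson ether synthesis that should stop after one alkylation, since the two hydroxyls are equivalent and the one that remains is held in a hydrogen bond to the acetyl carbonyl.

Step 12
Reactants: 17 4-(benzyloxy)-3-[5,7-bis(benzyloxy)-2-(4-methoxyphenyl)-4-oxo-4H-chromen-8-yl]benzaldehyde; 19 1-[2-(benzyloxy)-6-hydroxy-4-methoxyphenyl]ethan-1-one
Product: 20 (E)-1-[2-(benzyloxy)-6-hydroxy-4-methoxyphenyl]-3-{4-(benzyloxy)-3-[5,7-bis(benzyloxy)-2-(4-methoxyphenyl)-4-oxo-4H-chromen-8-yl]phenyl}prop-2-en-1-one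
Conditions: KOH (50% aq.), EtOH/THF, rt
Reagents that add atoms: none
Why: Claisen–Schmidt condensation between a non-enolisable aryl aldehyde and a methyl ketone; E1cB dehydration should give the conjugated (E)-enone as the thermodynamic product.

Step 13
Reactants: 20 (E)-1-[2-(benzyloxy)-6-hydroxy-4-methoxyphenyl]-3-{4-(benzyloxy)-3-[5,7-bis(benzyloxy)-2-(4-methoxyphenyl)-4-oxo-4H-chromen-8-yl]phenyl}prop-2-en-1-one
Product: 21 5-(benzyloxy)-2-{4-(benzyloxy)-3-[5,7-bis(benzyloxy)-2-(4-methoxyphenyl)-4-oxo-4H-chromen-8-yl]phenyl}-7-methoxy-4H-chromen-4-one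
Conditions: I2 (10 mol%), DMSO, 120 °C
Reagents that add atoms: none
Why: Iodine-catalysed oxidative cyclisation of an ortho-hydroxychalcone to a flavone with DMSO as terminal oxidant; only the one free phenol can close the ring, which places benzyloxy at C5 and methoxy at C7.

Step 14
Reactants: 21 5-(benzyloxy)-2-{4-(benzyloxy)-3-[5,7-bis(benzyloxy)-2-(4-methoxyphenyl)-4-oxo-4H-chromen-8-yl]phenyl}-7-methoxy-4H-chromen-4-one
Product: 22 putraflavone
Conditions: H2 (1 atm), 10% Pd/C, THF/MeOH, rt
Reagents that add atoms: none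
Why: Catalytic hydrogenolysis of four aryl benzyl ethers; the methyl ethers, the chromenone C2–C3 double bonds and the carbonyls should be untouched at 1 atm and room temperature.

**Compound list**

1 | 5-fluororesorcinol (5-fluorobenzene-1,3-diol) | Oc1cc(O)cc(F)c1 | starting material
2 | 1,3-bis(benzyloxy)-5-fluorobenzene | Fc1cc(OCc2ccccc2)cc(OCc2ccccc2)c1 | intermediate
3 | 1,5-bis(benzyloxy)-2,4-dibromo-3-fluorobenzene | Fc1c(Br)c(OCc2ccccc2)cc(OCc2ccccc2)c1Br | intermediate
4 | [4,6-bis(benzyloxy)-3-bromo-2-fluorophenyl]lithium | [Li]c1c(F)c(Br)c(OCc2ccccc2)cc1OCc1ccccc1 | intermediate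
5 | 1-[4,6-bis(benzyloxy)-3-bromo-2-fluorophenyl]ethan-1-one | CC(=O)c1c(F)c(Br)c(OCc2ccccc2)cc1OCc1ccccc1 | intermediate
6 | 3-bromo-4-hydroxybenzaldehyde | O=Cc1ccc(O)c(Br)c1 | starting material
7 | 4-(benzyloxy)-3-bromobenzaldehyde | O=Cc1ccc(OCc2ccccc2)c(Br)c1 | intermediate
8 | 2-[4-(benzyloxy)-3-bromophenyl]-1,3-dioxolane | Brc1cc(C2OCCO2)ccc1OCc1ccccc1 | intermediate
9 | 2-[2-(benzyloxy)-5-(1,3-dioxolan-2-yl)phenyl]-4,4,5,5-tetramethyl-1,3,2-dioxaborolane | CC1(C)OB(OC1(C)C)c1cc(C2OCCO2)ccc1OCc1ccccc1 | intermediate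
10 | 1-{4,6-bis(benzyloxy)-3-[2-(benzyloxy)-5-(1,3-dioxolan-2-yl)phenyl]-2-fluorophenyl}ethan-1-one | CC(=O)c1c(F)c(-c2cc(C3OCCO3)ccc2OCc2ccccc2)c(OCc2ccccc2)cc1OCc1ccccc1 | intermediate
11 | 4-methoxybenzoyl chloride | COc1ccc(cc1)C(Cl)=O | starting material
12 | lithium enolate of ketone 10 (lithium 1-arylethen-1-olate) | [Li+].[O-]C(=C)c1c(F)c(-c2cc(C3OCCO3)ccc2OCc2ccccc2)c(OCc2ccccc2)cc1OCc1ccccc1 | intermediate
13 | 1-{4,6-bis(benzyloxy)-3-[2-(benzyloxy)-5-(1,3-dioxolan-2-yl)phenyl]-2-fluorophenyl}-3-(4-methoxyphenyl)propane-1,3-dione | COc1ccc(cc1)C(=O)CC(=O)c1c(F)c(-c2cc(C3OCCO3)ccc2OCc2ccccc2)c(OCc2ccccc2)cc1OCc1ccccc1 | intermediate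
14 | potassium (Z)-enolate of diketone 13, oxygen anion on the 4-methoxyphenyl side | COc1ccc(cc1)/C([O-])=C/C(=O)c1c(F)c(-c2cc(C3OCCO3)ccc2OCc2ccccc2)c(OCc2ccccc2)cc1OCc1ccccc1.[K+] | intermediate
15 | potassium 5,7-bis(benzyloxy)-8-[2-(benzyloxy)-5-(1,3-dioxolan-2-yl)phenyl]-8a-fluoro-2-(4-methoxyphenyl)-8aH-chromen-4-olate (racemic at C8a, transient) | COc1ccc(cc1)C1=CC([O-])=C2C(OCc3ccccc3)=CC(OCc3ccccc3)=C(-c3cc(C4OCCO4)ccc3OCc3ccccc3)C2(F)O1.[K+] | intermediate
16 | 5,7-bis(benzyloxy)-8-[2-(benzyloxy)-5-(1,3-dioxolan-2-yl)phenyl]-2-(4-methoxyphenyl)-4H-chromen-4-one | COc1ccc(cc1)-c1cc(=O)c2c(OCc3ccccc3)cc(OCc3ccccc3)c(-c3cc(C4OCCO4)ccc3OCc3ccccc3)c2o1 | intermediate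
17 | 4-(benzyloxy)-3-[5,7-bis(benzyloxy)-2-(4-methoxyphenyl)-4-oxo-4H-chromen-8-yl]benzaldehyde | COc1ccc(cc1)-c1cc(=O)c2c(OCc3ccccc3)cc(OCc3ccccc3)c(-c3cc(C=O)ccc3OCc3ccccc3)c2o1 | intermediate
18 | 2',6'-dihydroxy-4'-methoxyacetophenone | CC(=O)c1c(O)cc(OC)cc1O | starting material
19 | 1-[2-(benzyloxy)-6-hydroxy-4-methoxyphenyl]ethan-1-one | CC(=O)c1c(O)cc(OC)cc1OCc1ccccc1 | intermediate
20 | (E)-1-[2-(benzyloxy)-6-hydroxy-4-methoxyphenyl]-3-{4-(benzyloxy)-3-[5,7-bis(benzyloxy)-2-(4-methoxyphenyl)-4-oxo-4H-chromen-8-yl]phenyl}prop-2-en-1-one | COc1ccc(cc1)-c1cc(=O)c2c(OCc3ccccc3)cc(OCc3ccccc3)c(-c3cc(/C=C/C(=O)c4c(O)cc(OC)cc4OCc4ccccc4)ccc3OCc3ccccc3)c2o1 | intermediate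
21 | 5-(benzyloxy)-2-{4-(benzyloxy)-3-[5,7-bis(benzyloxy)-2-(4-methoxyphenyl)-4-oxo-4H-chromen-8-yl]phenyl}-7-methoxy-4H-chromen-4-one | COc1ccc(cc1)-c1cc(=O)c2c(OCc3ccccc3)cc(OCc3ccccc3)c(-c3cc(-c4cc(=O)c5c(OCc6ccccc6)cc(OC)cc5o4)ccc3OCc3ccccc3)c2o1 | intermediate
22 | putraflavone, 5,7-dihydroxy-8-[2-hydroxy-5-(5-hydroxy-7-methoxy-4-oxo-4H-chromen-2-yl)phenyl]-2-(4-methoxyphenyl)-4H-chromen-4-one | COc1ccc(-c2cc(=O)c3c(O)cc(O)c(-c4cc(-c5cc(=O)c6c(O)cc(OC)cc6o5)ccc4O)c3o2)cc1 | target

**Count**

Total step count: 14.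
Longest linear sequence: 10 steps (steps 1, 2, 3, 7, 8, 9, 10, 12, 13, 14).

**Steps most likely to fail, with fallbacks**

First, step 9. Fluoride displacement on the electron-rich ring may be slow. Retro-Claisen cleavage of the diketone by traces of hydroxide, or loss of benzyl groups at high temperature, could then consume the precursor. The fallback sets out from boronate 9 and comes back at 16; it builds the pyranone first, closing it at O1''–C2'', and makes the biaryl bond last. Commercial 1-[2,4-bis(benzyloxy)-6-hydroxyphenyl]ethan-1-one is iodinated ortho to its free hydroxyl (I2, HIO3, aq. EtOH), which should give 1-[4,6-bis(benzyloxy)-2-hydroxy-3-iodophenyl]ethan-1-one F1. Claisen–Schmidt condensation with 4-methoxybenzaldehyde (KOH, EtOH) should give (E)-1-[4,6-bis(benzyloxy)-2-hydroxy-3-iodophenyl]-3-(4-methoxyphenyl)prop-2-en-1-one F2. Oxidative cyclisation (I2, DMSO, 120 °C) through the only free hydroxyl should give 5,7-bis(benzyloxy)-8-iodo-2-(4-methoxyphenyl)-4H-chromen-4-one F3. Suzuki–Miyaura coupling of this iodide with 9 (Pd(OAc)2, SPhos, K3PO4, toluene/H2O, 90 °C) should then deliver 16.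

Second, step 7. Protodeboronation of the ortho-alkoxy boronate, or base-induced side reactions of the methyl ketone, may outrun transmetalation at the crowded bromide. The fallback sets out from bromide 8 (with 5) and comes back at 10; it uses a base-free Negishi coupling. Bromine–lithium exchange on 8 (n-BuLi, THF, −78 °C) should give [2-(benzyloxy)-5-(1,3-dioxolan-2-yl)phenyl]lithium F4. Addition of ZnCl2 converts it into [2-(benzyloxy)-5-(1,3-dioxolan-2-yl)phenyl]zinc chloride F5. This arylzinc does not add to ketones and should couple with 5 (Pd(OAc)2, RuPhos, THF, 65 °C) to give 10.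

Third, step 12. Hydroxide may open pyranone ring C'' during the slow aldol condensation of the deactivated phenoxide ketone, or the condensation may stall. The fallback sets out from aldehyde 17 (with 19) and comes back at 21; it replaces the chalcone path by a Baker–Venkataraman sequence without hydroxide. Pinnick oxidation of 17 (NaClO2, NaH2PO4, 2-methylbut-2-ene, t-BuOH/THF/H2O) should give 4-(benzyloxy)-3-[5,7-bis(benzyloxy)-2-(4-methoxyphenyl)-4-oxo-4H-chromen-8-yl]benzoic acid F6. Esterification with the free phenol of 19 (EDC·HCl, DMAP, CH2Cl2) should give 2-acetyl-3-(benzyloxy)-5-methoxyphenyl 4-(benzyloxy)-3-[5,7-bis(benzyloxy)-2-(4-methoxyphenyl)-4-oxo-4H-chromen-8-yl]benzoate F7. Baker–Venkataraman acyl transfer (LiHMDS, THF, −78 °C to 0 °C) should give 1-[2-(benzyloxy)-6-hydroxy-4-methoxyphenyl]-3-{4-(benzyloxy)-3-[5,7-bis(benzyloxy)-2-(4-methoxyphenyl)-4-oxo-4H-chromen-8-yl]phenyl}propane-1,3-dione F8. Cyclodehydration (TsOH·H2O, toluene, 80 °C) should then give 21.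

**Further compounds**

F1 | step 9 | 1-[4,6-bis(benzyloxy)-2-hydroxy-3-iodophenyl]ethan-1-one | CC(=O)c1c(O)c(I)c(OCc2ccccc2)cc1OCc1ccccc1
F2 | step 9 | (E)-1-[4,6-bis(benzyloxy)-2-hydroxy-3-iodophenyl]-3-(4-methoxyphenyl)prop-2-en-1-one | COc1ccc(/C=C/C(=O)c2c(O)c(I)c(OCc3ccccc3)cc2OCc2ccccc2)cc1
F3 | step 9 | 5,7-bis(benzyloxy)-8-iodo-2-(4-methoxyphenyl)-4H-chromen-4-one | COc1ccc(cc1)-c1cc(=O)c2c(OCc3ccccc3)cc(OCc3ccccc3)c(I)c2o1
F4 | step 7 | [2-(benzyloxy)-5-(1,3-dioxolan-2-yl)phenyl]lithium | [Li]c1cc(C2OCCO2)ccc1OCc1ccccc1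
F5 | step 7 | [2-(benzyloxy)-5-(1,3-dioxolan-2-yl)phenyl]zinc chloride | Cl[Zn]c1cc(C2OCCO2)ccc1OCc1ccccc1
F6 | step 12 | 4-(benzyloxy)-3-[5,7-bis(benzyloxy)-2-(4-methoxyphenyl)-4-oxo-4H-chromen-8-yl]benzoic acid | COc1ccc(cc1)-c1cc(=O)c2c(OCc3ccccc3)cc(OCc3ccccc3)c(-c3cc(C(O)=O)ccc3OCc3ccccc3)c2o1
F7 | step 12 | 2-acetyl-3-(benzyloxy)-5-methoxyphenyl 4-(benzyloxy)-3-[5,7-bis(benzyloxy)-2-(4-methoxyphenyl)-4-oxo-4H-chromen-8-yl]benzoate | COc1ccc(cc1)-c1cc(=O)c2c(OCc3ccccc3)cc(OCc3ccccc3)c(-c3cc(C(=O)Oc4cc(OC)cc(OCc5ccccc5)c4C(C)=O)ccc3OCc3ccccc3)c2o1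
F8 | step 12 | 1-[2-(benzyloxy)-6-hydroxy-4-methoxyphenyl]-3-{4-(benzyloxy)-3-[5,7-bis(benzyloxy)-2-(4-methoxyphenyl)-4-oxo-4H-chromen-8-yl]phenyl}propane-1,3-dione | COc1ccc(cc1)-c1cc(=O)c2c(OCc3ccccc3)cc(OCc3ccccc3)c(-c3cc(C(=O)CC(=O)c4c(O)cc(OC)cc4OCc4ccccc4)ccc3OCc3ccccc3)c2o1
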